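**Plan**
- The C1 acid is traced back to a silyl-protected primary alcohol. The first cut is C14–C15, in the interior of the unfunctionalised (CH2)18 tether C5–C22 that joins the C3=C4 alkene to the arene. Both carbons are plain primary centres with no neighbouring group, so the bond can be made from two acids that each lose their carboxyl carbon.
- Further cuts: C4–C5 (vinyl iodide plus the alkylborane of methyl undec-10-enoate) and C22–aryl (aryl Grignard reagent plus 9-bromononanoic acid).
- Forward: the head is built linearly from the hydroxy ester and joined at C4–C5 by Suzuki coupling. The tail acid is made separately, and the two N-acyloxyphthalimides are united at C14–C15. C1 is then oxidised and the phenol released; no ring is formed.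
- Stereochemistry: C2 comes from methyl (R)-3-hydroxy-2-methylpropanoate (its ester carbon becomes C3, its CH2OH becomes C1). The 3E geometry comes from syn-hydrozirconation/iodination of a methylalkyne and a stereoretentive Suzuki coupling.

Key step: step 12

Remark: numbering follows the target acid (C1 = carboxyl carbon, C22 = benzylic carbon). Undecylenic acid is used as its commercial methyl ester, so that the carboxyl group is inert during hydroboration and coupling.

**Route**

Step 1
Reactants: 1 methyl (R)-3-hydroxy-2-methylpropanoate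
Product: 2 methyl (R)-3-(tert-butyldimethylsilyloxy)-2-methylpropanoate
Conditions: TBSCl, imidazole, CH2Cl2, 0 °C to rt
Reagents that add atoms: tert-butyldimethylsilyl chloride, CC(C)(C)[Si](C)(C)Cl
Why: Imidazole-promoted silylation of the primary alcohol (silyl ether formation) masks the future C1 oxygen without touching the α-stereocentre.

Step 2
Reactants: 2 methyl (R)-3-(tert-butyldimethylsilyloxy)-2-methylpropanoate
Product: 3 (R)-3-(tert-butyldimethylsilyloxy)-2-methylpropanal
Conditions: i-Bu2AlH (1.1 equiv), CH2Cl2, −78 °C; aq. potassium sodium tartrate work-up; used crude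
Reagents that add atoms: none
Why: Partial ester reduction with i-Bu2AlH at −78 °C stops at the aluminium hemiacetal, which releases the aldehyde only on work-up, and the non-basic conditions leave the α-stereocentre intact.

Step 3
Reactants: 3 (R)-3-(tert-butyldimethylsilyloxy)-2-methylpropanal
Product: 4 (S)-tert-butyl(2-methylbut-3-yn-1-yloxy)dimethylsilane
Conditions: dimethyl (1-diazo-2-oxopropyl)phosphonate, K2CO3, MeOH, 0 °C to rt
Reagents that add atoms: dimethyl (1-diazo-2-oxopropyl)phosphonate, CC(=O)C(=[N+]=[N-])P(=O)(OC)OC
Why: In this Ohira–Bestmann (Seyferth–Gilbert) homologation, methanolysis of the reagent gives the diazomethylphosphonate anion, which olefinates the aldehyde and then loses N2 with a 1,2-hydrogen shift to the terminal alkyne, the low temperature limiting enolisation of 3.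

Step 4
Reactants: 4 (S)-tert-butyl(2-methylbut-3-yn-1-yloxy)dimethylsilane
Product: 6 (S)-tert-butyldimethyl(2-methylpent-3-yn-1-yloxy)silane, via lithium acetylide 5 (not isolated)
Conditions: n-BuLi, THF, −78 °C; then MeI, −78 °C to rt
Reagents that add atoms: iodomethane, CI
Why: Deprotonation of the terminal alkyne and SN2 alkylation of the lithium acetylide with MeI installs the carbon that becomes the C4 methyl group.

Step 5
Reactants: 6 (S)-tert-butyldimethyl(2-methylpent-3-yn-1-yloxy)silane
Product: 8 tert-butyl{[(2S,3E)-4-iodo-2-methylpent-3-en-1-yl]oxy}dimethylsilane, via alkenylzirconocene chloride 7 (not isolated)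
Conditions: Cp2Zr(H)Cl (2 equiv), THF, 50 °C; then I2, THF, 0 °C, dark
Reagents that add atoms: iodine, II
Why: Syn-hydrozirconation with excess Cp2Zr(H)Cl under warming equilibrates to the isomer with zirconium on the methyl-bearing carbon remote from the branched C2, and iodinolysis of the C–Zr bond with retention fixes the (E)-trisubstituted vinyl iodide.

Step 6
Reactants: 9 methyl undec-10-enoate; 8 tert-butyl{[(2S,3E)-4-iodo-2-methylpent-3-en-1-yl]oxy}dimethylsilane
Product: 11 methyl (12E,14S)-15-(tert-butyldimethylsilyloxy)-12,14-dimethylpentadec-12-enoate, via B-alkyl-9-BBN adduct 10 (not isolated)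
Conditions: 9, 9-BBN, THF, 0 °C to rt; then 8, PdCl2(dppf) (5 mol%), AsPh3, Cs2CO3, DMF/THF/H2O, rt
Reagents that add atoms: none
Why: Anti-Markovnikov hydroboration of the terminal alkene by 9-BBN followed by B-alkyl Suzuki–Miyaura coupling, which proceeds with retention at the vinyl iodide, forms C4–C5 and fixes the 3E geometry while the methyl ester and the silyl ether stay inert.

Step 7
Reactants: 11 methyl (12E,14S)-15-(tert-butyldimethylsilyloxy)-12,14-dimethylpentadec-12-enoate
Product: 12 (12E,14S)-15-(tert-butyldimethylsilyloxy)-12,14-dimethylpentadec-12-enoic acid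
Conditions: LiOH, THF/MeOH/H2O, rt; then 0.5 M HCl to pH 4, 0 °C
Reagents that add atoms: lithium hydroxide, [Li+].[OH-]
Why: Saponification of the unhindered methyl ester by LiOH is routine, and the primary TBS ether and the stereocentre, which has no adjacent carbonyl group, are unaffected by hydroxide or by the brief cold acidification.

Step 8
Reactants: 12 (12E,14S)-15-(tert-butyldimethylsilyloxy)-12,14-dimethylpentadec-12-enoic acid
Product: 13 1,3-dioxoisoindolin-2-yl (12E,14S)-15-(tert-butyldimethylsilyloxy)-12,14-dimethylpentadec-12-enoate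
Conditions: N-hydroxyphthalimide, DIC, DMAP (10 mol%), CH2Cl2, rt
Reagents that add atoms: N-hydroxyphthalimide, O=C1c2ccccc2C(=O)N1O
Why: Carbodiimide-mediated (Steglich-type) esterification with N-hydroxyphthalimide gives the redox-active ester under neutral conditions.

Step 9
Reactants: 14 4-bromophenol
Product: 15 (4-bromophenoxy)triisopropylsilane
Conditions: TIPSCl, imidazole, DMF, rt
Reagents that add atoms: triisopropylsilyl chloride, CC(C)[Si](Cl)(C(C)C)C(C)C
Why: Imidazole-promoted silylation gives the bulky aryl TIPS ether, which tolerates Grignard formation, single-electron reduction, acidic methanolysis and the later oxidations.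

Step 10
Reactants: 15 (4-bromophenoxy)triisopropylsilane; 16 9-bromononanoic acid
Product: 19 9-[4-(triisopropylsilyloxy)phenyl]nonanoic acid, via aryl Grignard reagent 17 (not isolated), via chloromagnesium 9-bromononanoate 18 (not isolated)
Conditions: 15, Mg, THF, reflux; separately 16, MeMgCl (1.0 equiv), THF, −20 °C; then 17 (1.5 equiv), Li2CuCl4 (5 mol%), THF, −20 °C to rt; aq. HCl to pH 3
Reagents that add atoms: none
Why: This copper-catalysed Grignard cross-coupling of an aryl Grignard reagent with a primary alkyl bromide is run on the preformed chloromagnesium carboxylate, so the acid proton is already removed and the carboxylate, a poor electrophile at low temperature, is spared.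

Step 11
Reactants: 19 9-[4-(triisopropylsilyloxy)phenyl]nonanoic acid
Product: 20 1,3-dioxoisoindolin-2-yl 9-[4-(triisopropylsilyloxy)phenyl]nonanoate
Conditions: N-hydroxyphthalimide, DIC, DMAP (10 mol%), CH2Cl2, rt
Reagents that add atoms: N-hydroxyphthalimide, O=C1c2ccccc2C(=O)N1O
Why: Carbodiimide-mediated (Steglich-type) esterification converts the acid into its redox-active N-acyloxyphthalimide without disturbing the aryl silyl ether.

Step 12
Reactants: 13 1,3-dioxoisoindolin-2-yl (12E,14S)-15-(tert-butyldimethylsilyloxy)-12,14-dimethylpentadec-12-enoate; 20 1,3-dioxoisoindolin-2-yl 9-[4-(triisopropylsilyloxy)phenyl]nonanoate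
Product: 21 tert-butyl{[(2S,3E)-2,4-dimethyl-22-[4-(triisopropylsilyloxy)phenyl]docos-3-en-1-yl]oxy}dimethylsilane
Conditions: 13 (1 equiv), 20 (3 equiv), NiCl2·6H2O (20 mol%), 2,2':6',2''-terpyridine (20 mol%), AgNO3 (0.3 equiv), NaI, DMF, Mg anode/reticulated vitreous carbon cathode, undivided cell, constant current, rt; aq. NH4Cl work-up
Reagents that add atoms: none
Why: Electrons from the cathode, relayed by low-valent nickel–terpyridine, reduce each N-acyloxyphthalimide, which fragments to phthalimide anion, CO2 and a primary alkyl radical (C14 of the head, C15 of the tail); both radicals are captured at nickel, and the resulting dialkylnickel species in the trivalent state reductively eliminates the C14–C15 bond while the Mg anode is consumed. The closest known reaction type is the nickel-electrocatalytic doubly decarboxylative C(sp3)–C(sp3) coupling of two redox-active esters, the reductive counterpart of a mixed Kolbe electrolysis, which is established for primary–primary pairs. No ring is closed and no stereocentre is created; the C2 stereocentre and the C3=C4 alkene lie ten or more atoms from the radical site, so neither cyclisation nor epimerisation is open to it. The only selectivity needed is cross- over homo-coupling, which is statistical for two primary radicals and is tilted towards the head fragment by using the two-step tail ester 20 in threefold excess. The reducing medium should leave both silyl ethers, the electron-rich arene and the trisubstituted alkene untouched, which an anodic coupling would not guarantee. Any tail homodimer that co-elutes can be carried on, since after step 13 only the cross-product bears a single hydroxyl group.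

Step 13
Reactants: 21 tert-butyl{[(2S,3E)-2,4-dimethyl-22-[4-(triisopropylsilyloxy)phenyl]docos-3-en-1-yl]oxy}dimethylsilane
Product: 22 (2S,3E)-2,4-dimethyl-22-[4-(triisopropylsilyloxy)phenyl]docos-3-en-1-ol
Conditions: camphorsulfonic acid (10 mol%), MeOH/CH2Cl2 (1:1), 0 °C
Reagents that add atoms: none
Why: Acid-catalysed methanolysis (desilylation) removes the unhindered primary alkyl TBS ether far faster than the bulky, acid-resistant aryl TIPS ether.

Step 14
Reactants: 22 (2S,3E)-2,4-dimethyl-22-[4-(triisopropylsilyloxy)phenyl]docos-3-en-1-ol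
Product: 23 (2S,3E)-2,4-dimethyl-22-[4-(triisopropylsilyloxy)phenyl]docos-3-enal
Conditions: Dess–Martin periodinane, pyridine, CH2Cl2, 0 °C; short filtration, used at once
Reagents that add atoms: none
Why: Dess–Martin oxidation under buffered, non-aqueous conditions gives the β,γ-unsaturated aldehyde without enolisation, and immediate use of the crude product avoids epimerisation at C2 or drift of the alkene into conjugation.

Step 15
Reactants: 23 (2S,3E)-2,4-dimethyl-22-[4-(triisopropylsilyloxy)phenyl]docos-3-enal
Product: 24 (2S,3E)-2,4-dimethyl-22-[4-(triisopropylsilyloxy)phenyl]docos-3-enoic acid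
Conditions: NaClO2, NaH2PO4, 2-methyl-2-butene (excess), t-BuOH/H2O, 0 °C to rt
Reagents that add atoms: sodium chlorite, [Na+].[O-]Cl=O
Why: Pinnick oxidation converts the aldehyde into the acid at mildly acidic pH while 2-methyl-2-butene consumes the hypochlorous acid, so the C3=C4 alkene, the C2 stereocentre and the aryl silyl ether are preserved.

Step 16
Reactants: 24 (2S,3E)-2,4-dimethyl-22-[4-(triisopropylsilyloxy)phenyl]docos-3-enoic acid
Product: 25 (2S,3E)-22-(4-hydroxyphenyl)-2,4-dimethyldocos-3-enoic acid
Conditions: Bu4NF (2.5 equiv), THF, 0 °C; then aq. NH4Cl/dilute HCl to pH 3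
Reagents that add atoms: none
Why: Fluoride-mediated desilylation cleaves the aryl TIPS ether through pentacoordinate silicon, while the acid is present as its carboxylate and is thereby shielded from α-deprotonation.

**Compound list**
1 | methyl (R)-3-hydroxy-2-methylpropanoate | COC(=O)[C@H](C)CO | starting material
2 | methyl (R)-3-(tert-butyldimethylsilyloxy)-2-methylpropanoate | COC(=O)[C@H](C)CO[Si](C)(C)C(C)(C)C | intermediate
3 | (R)-3-(tert-butyldimethylsilyloxy)-2-methylpropanal | O=C[C@H](C)CO[Si](C)(C)C(C)(C)C | intermediate
4 | (S)-tert-butyl(2-methylbut-3-yn-1-yloxy)dimethylsilane | C#C[C@H](C)CO[Si](C)(C)C(C)(C)C | intermediate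
5 | lithium acetylide of 4 (not isolated) | [Li]C#C[C@H](C)CO[Si](C)(C)C(C)(C)C | intermediate
6 | (S)-tert-butyldimethyl(2-methylpent-3-yn-1-yloxy)silane | CC#C[C@H](C)CO[Si](C)(C)C(C)(C)C | intermediate
7 | chlorobis(cyclopentadienyl)[(2E,4S)-5-(tert-butyldimethylsilyloxy)-4-methylpent-2-en-2-yl]zirconium (not isolated) | C/C(=C\[C@H](C)CO[Si](C)(C)C(C)(C)C)[Zr](Cl)(C1C=CC=C1)C1C=CC=C1 | intermediate
8 | tert-butyl{[(2S,3E)-4-iodo-2-methylpent-3-en-1-yl]oxy}dimethylsilane | C/C(I)=C\[C@H](C)CO[Si](C)(C)C(C)(C)C | intermediate
9 | methyl undec-10-enoate | C=CCCCCCCCCC(=O)OC | starting material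
10 | methyl 11-(9-borabicyclo[3.3.1]nonan-9-yl)undecanoate (not isolated) | COC(=O)CCCCCCCCCCB1C2CCCC1CCC2 | intermediate
11 | methyl (12E,14S)-15-(tert-butyldimethylsilyloxy)-12,14-dimethylpentadec-12-enoate | C/C(=C\[C@H](C)CO[Si](C)(C)C(C)(C)C)CCCCCCCCCCC(=O)OC | intermediate
12 | (12E,14S)-15-(tert-butyldimethylsilyloxy)-12,14-dimethylpentadec-12-enoic acid | C/C(=C\[C@H](C)CO[Si](C)(C)C(C)(C)C)CCCCCCCCCCC(=O)O | intermediate
13 | 1,3-dioxoisoindolin-2-yl (12E,14S)-15-(tert-butyldimethylsilyloxy)-12,14-dimethylpentadec-12-enoate | C/C(=C\[C@H](C)CO[Si](C)(C)C(C)(C)C)CCCCCCCCCCC(=O)ON1C(=O)c2ccccc2C1=O | intermediate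
14 | 4-bromophenol | Oc1ccc(Br)cc1 | starting material
15 | (4-bromophenoxy)triisopropylsilane | CC(C)[Si](Oc1ccc(Br)cc1)(C(C)C)C(C)C | intermediate
16 | 9-bromononanoic acid | OC(=O)CCCCCCCCBr | starting material
17 | 4-(triisopropylsilyloxy)phenylmagnesium bromide (not isolated) | Br[Mg]c1ccc(O[Si](C(C)C)(C(C)C)C(C)C)cc1 | intermediate
18 | chloromagnesium 9-bromononanoate (not isolated) | BrCCCCCCCCC(=O)O[Mg]Cl | intermediate
19 | 9-[4-(triisopropylsilyloxy)phenyl]nonanoic acid | OC(=O)CCCCCCCCc1ccc(O[Si](C(C)C)(C(C)C)C(C)C)cc1 | intermediate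
20 | 1,3-dioxoisoindolin-2-yl 9-[4-(triisopropylsilyloxy)phenyl]nonanoate | O=C(CCCCCCCCc1ccc(O[Si](C(C)C)(C(C)C)C(C)C)cc1)ON1C(=O)c2ccccc2C1=O | intermediate
21 | tert-butyl{[(2S,3E)-2,4-dimethyl-22-[4-(triisopropylsilyloxy)phenyl]docos-3-en-1-yl]oxy}dimethylsilane | C/C(=C\[C@H](C)CO[Si](C)(C)C(C)(C)C)CCCCCCCCCCCCCCCCCCc1ccc(O[Si](C(C)C)(C(C)C)C(C)C)cc1 | intermediate
22 | (2S,3E)-2,4-dimethyl-22-[4-(triisopropylsilyloxy)phenyl]docos-3-en-1-ol | C/C(=C\[C@H](C)CO)CCCCCCCCCCCCCCCCCCc1ccc(O[Si](C(C)C)(C(C)C)C(C)C)cc1 | intermediate
23 | (2S,3E)-2,4-dimethyl-22-[4-(triisopropylsilyloxy)phenyl]docos-3-enal | C/C(=C\[C@H](C)C=O)CCCCCCCCCCCCCCCCCCc1ccc(O[Si](C(C)C)(C(C)C)C(C)C)cc1 | intermediate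
24 | (2S,3E)-2,4-dimethyl-22-[4-(triisopropylsilyloxy)phenyl]docos-3-enoic acid | C/C(=C\[C@H](C)C(=O)O)CCCCCCCCCCCCCCCCCCc1ccc(O[Si](C(C)C)(C(C)C)C(C)C)cc1 | intermediate
25 | (2S,3E)-22-(4-hydroxyphenyl)-2,4-dimethyldocos-3-enoic acid | C/C(=C\[C@H](C)C(=O)O)CCCCCCCCCCCCCCCCCCc1ccc(O)cc1 | target

**Step count**
Total: 16 steps. Longest linear sequence: 13 steps (steps 1–8, then 12–16); the tail branch (steps 9–11) joins at step 12.

**Steps most likely to fail**

Step 12. The two primary radicals may pair statistically in favour of the homodimers, or the esters may be reduced to the alkanes at the cathode before they meet nickel, so that little cross-product forms. The fallback keeps the C14–C15 bond and ester 13 but generates only one radical. It sets out from aryl bromide 15 through its Grignard reagent 17. Reagent 17 is coupled with an excess of 1,8-dibromooctane (Li2CuCl4 catalyst, THF, 0 °C) to give [4-(8-bromooctyl)phenoxy]triisopropylsilane F1. Magnesium insertion in THF gives 8-[4-(triisopropylsilyloxy)phenyl]octylmagnesium bromide F2. Transmetalation with ZnCl2 (0.5 equiv) gives bis{8-[4-(triisopropylsilyloxy)phenyl]octyl}zinc F3. A nickel-catalysed decarboxylative alkyl–alkyl Negishi coupling of 13 with F3 (NiCl2(dme), 4,4'-di-tert-butyl-2,2'-bipyridine, THF/DMF, rt) should then pair the C14 radical with an organometallic C15 partner, and the route is rejoined at 21.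

Step 10. Transmetalation of the electron-rich aryl Grignard reagent to copper may be slow, so that biaryl formation, halogen–metal exchange or attack on the carboxylate competes with alkylation. The fallback sets out from aryl bromide 15 and avoids the organomagnesium altogether. Sonogashira coupling with commercial non-8-ynoic acid (PdCl2(PPh3)2, CuI, Et3N, DMF, 70 °C) should give 9-[4-(triisopropylsilyloxy)phenyl]non-8-ynoic acid F4. Hydrogenation of the alkyne (H2, Pd/C, EtOAc, rt), which the aryl silyl ether tolerates, rejoins the route at 19.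

Step 3. Carbonate in methanol may enolise aldehyde 3 before it is olefinated, eroding the enantiopurity of the future C2. The fallback sets out from 3 and uses a Corey–Fuchs sequence with no basic protic medium. CBr4 and PPh3 in CH2Cl2 at 0 °C (2,6-lutidine as buffer) should give (S)-tert-butyl(4,4-dibromo-2-methylbut-3-en-1-yloxy)dimethylsilane F5. Treatment with n-BuLi (2.2 equiv, THF, −78 °C) effects bromine–lithium exchange and Fritsch–Buttenberg–Wiechell rearrangement to the lithium acetylide 5, which is methylated with MeI in the same flask. The route is rejoined at 6, and alkyne 4 is bypassed.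

**Further compounds**
F1 | step 12 | [4-(8-bromooctyl)phenoxy]triisopropylsilane | BrCCCCCCCCc1ccc(O[Si](C(C)C)(C(C)C)C(C)C)cc1
F2 | step 12 | 8-[4-(triisopropylsilyloxy)phenyl]octylmagnesium bromide | Br[Mg]CCCCCCCCc1ccc(O[Si](C(C)C)(C(C)C)C(C)C)cc1
F3 | step 12 | bis{8-[4-(triisopropylsilyloxy)phenyl]octyl}zinc | CC(C)[Si](Oc1ccc(CCCCCCCC[Zn]CCCCCCCCc2ccc(O[Si](C(C)C)(C(C)C)C(C)C)cc2)cc1)(C(C)C)C(C)C
F4 | step 10 | 9-[4-(triisopropylsilyloxy)phenyl]non-8-ynoic acid | OC(=O)CCCCCCC#Cc1ccc(O[Si](C(C)C)(C(C)C)C(C)C)cc1
F5 | step 3 | (S)-tert-butyl(4,4-dibromo-2-methylbut-3-en-1-yloxy)dimethylsilane | BrC(Br)=C[C@H](C)CO[Si](C)(C)C(C)(C)C
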